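All runs are simulated on assumed constants, and the scatter is random.

The amounts in the red run, which is this same flask followed up to 80.0 min, are our starting point: how much of the substrate charged has reached either product.

- red: substrate 30 mM; first nucleophile 0.60 equiv; second nucleophile 1 equiv; the very flask that is asked about, followed so far
- flask: substrate 30 mM; first nucleophile 0.600 equiv; second nucleophile 1.00 equiv; time 10 h

red run (percent of the substrate charged)

| time / min | other capture product / % | target / % |
|---|---|---|
| 6.00 | 2.1 | 0.9 |
| 12.0 | 4.4 | 1.9 |
| 30.0 | 14.6 | 1.3 |
| 80.0 | 34.0 | 1.6 |

(each reading ± 0.5 percentage points)



- share of other capture product in other capture product plus target at 6.0 min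
- share of other capture product in other capture product plus target at 1.0 h
- share of other capture product in other capture product plus target at 10 h
- which of other capture product and target there is more of at 10 h

- We work with the fraction left, the part of the substrate charged that stands in neither product; the last readings put it at 64.4% at 80.0 min.
- Dividing the logarithm of one over the fraction left by the time gives 0.330 h⁻¹, the capture constant, as read from these readings.
- At 6.0 min we need no constant, since the first readings give a share of 70.0% directly, though it is rough with a scatter of 0.5 percentage points.
- At 1.0 h the constant leaves 71.9%; if the target holds at its last reading of 1.6%, the share is 94.3%.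
- At 10 h the same constant leaves 3.69%, and the same target gives a share of 98.3%.
- The weak link is the constancy of that constant. As a trial, which is our assumption and no reading, we let the rate fall with the square of the fraction left, the form for a capture that joins substrate and second nucleophile, charged equally, in one step.
- Reforged in that way, the reading at 80.0 min leaves 19.4% at 10 h and gives a share of 98.0%. The two routes differ by 0.32 points, so we commit to about 98.0%, with the other capture product ahead.
- The forecast says 71%, 94.5% and 96%, with other capture product ahead, and it reads the target as one that “stays flat within the scatter”. Our share at 10 h stands higher than its own.

- The flask gives 66.7%, 94.4% and 99.3%, with other capture product ahead; at 10.0 h it holds 0.601% of target against 89.3% of other capture product.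

    substrate ⇌ intermediate (K = 0.0820, k = 0.430 h⁻¹)
    first nucleophile + intermediate ⇌ target (K = 79.0 M⁻¹, k = 1600 M⁻¹ h⁻¹)
    second nucleophile + intermediate → other capture product (k = 950 M⁻¹ h⁻¹)
    intermediate → side product (k = 0.200 h⁻¹)

- The capture constant's 71.9% left at 1.0 h stands beside 71.2% in this flask. At 10 h the flask's fraction left corresponds to a constant of 0.229 h⁻¹, and the neighbour flask with 0.240 equiv of first nucleophile gives 0.228 h⁻¹.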